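The numbers in the tables were computed on assumed constants; the scatter is artificial.

Watch the starting material.

| flask | starting material | reagent in the second phase | protic impurity | remark | time | volume of the second phase over the first |
|---|---|---|---|---|---|---|
| Friday's | 0.48 M | 0.384 M | 6.4 mM | run made earlier |  |  |
| flask | 0.32 M | 0.384 M | 6.40 mM |  | 12 min | 0.50 |

- Friday's (time / min: target / %, starting material / %): 0.833: 8.2, 87.8; 2.00: 22.6, 70.0; 2.50: 24.3, 65.0; 4.00: 36.2, 53.7

(standard deviation of a reading: 1 percentage point)

- in the second phase: reagent in the second phase; everything else is in the first
- charges count per volume of the first phase; a concentration in a rate is the amount of a species over the volume of its own phase; every rate counts per litre of the first phase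
- what was read earlier has a scatter of 1 percentage point, one standard deviation
- reactions considered so far: reagent in the reaction phase <-> reagent in the second phase; target <-> isomer of the product; starting material + reagent in the reaction phase -> target; starting material + protic impurity -> quenched substrate
- the earlier runs hold the two phases in the same ratio of volumes as the flask asked about

- alder: doubling the transfer coefficient of the reagent in the second phase, all else as stated
- larch: doubling the amount of reagent in the second phase, all else as stated

- how much target there is at 12 min, in percent of the starting material charged
- the change that raises the amount of target at 12 min, in percent of the starting material charged most ("none" if none brings more than 2 percentage points) (alder / larch / none)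
- amount of target at 12 min, in percent of the starting material charged, after alder

Take Friday's run first. If starting material is lost in proportion to what is left, the pseudo-first-order case, one number describes the run. It is the log of charge over remainder, divided by time. Call it the fade constant. The last reading gives 0.155 min⁻¹, and the first gives 0.156 min⁻¹. The two readings between give 0.178 min⁻¹ and 0.172 min⁻¹, beyond the scatter, so the constant moves by up to 14.7% and the close match of first and last proves no constancy. I carry the last value, which spans a longer time than the others, with a half-life of 4.46 min.

My reckoning freezes it for the flask, which carries the same 0.384 M of reagent in the second phase. That is an assumption, since the flask has less starting material. At 12 min it leaves 15.5%. Protic impurity can quench 2.00%. The rest, 82.5%, is target plus isomer of the product. Friday's readings taken together put 77.3% of that pair in target, so I expect 63.8% of target.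

The first reading, at 0.833 min, comes well before that half-life, yet its constant is already about the last reading's. So I expect little from alder. If larch doubles the constant, target reaches 73.9%, so I choose larch.

The forecast says 74%, between 68% and 79%, which is more than my figure. After alder it says 76%, between 71% and 81%. It also picks larch, on the ground that “Doubling reagent speeds transfer and also raises the excess”.

The flask gives 61.9% of target and 62.4% after alder. The better change is larch, worth 13 percentage points against 0.49 points.

    reagent in the reaction phase ⇌ reagent in the second phase, rate k1*([reagent in the reaction phase] - [reagent in the second phase]/K1) per volume of the first phase (partition coefficient = 0.810, kL = 0.00970 s⁻¹)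
    target ⇌ isomer of the product (K = 0.300, k = 0.0320 s⁻¹)
    starting material + reagent in the reaction phase → target (k = 0.0180 M⁻¹ s⁻¹)
    starting material + protic impurity → quenched substrate (k = 1.70 M⁻¹ s⁻¹)

This flask still holds 17.6% of starting material at 12.0 min, so its fade constant over the run is 0.145 min⁻¹, less than Friday's 0.155 min⁻¹. By then the half-life of starting material through reagent in the reaction phase is 7.2 min, longer than Friday's 4.46 min, and c(reagent in the reaction phase) has gone from 0.203 M at 1.20 min to 0.0893 M. The neighbour charged with 1.3 M of starting material, more than the reagent charge, has a fade constant of 0.0297 min⁻¹, with c(reagent in the reaction phase) at 2.09 × 10⁻⁴ M and 70.0% of starting material left.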